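## Retrosynthetic overview

1. Target ⇐ singlet-oxygen ene reaction on the only alkene (C7=C8) of the bicyclic epoxy hydroxy lactone; this last step sets C8.
2. 14-membered carbocycle (ring B, formed last) ⇐ ring-closing metathesis at C13=C14, then diimide reduction.
3. Oxirane at C11/C12 (formed second) ⇐ allylic oxidation of the terminal E-methyl, Sharpless epoxidation, oxidation, methylenation.
4. Six-membered lactone (ring A, formed first; C1, C15, C3, C4) ⇐ Ireland–Claisen rearrangement of an (R)-butenyl propanoate, then opening of a Sharpless 2,3-epoxide by the new acid with inversion at C3.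
5. Carbon sources: (2E,6E)-farnesol (C2–C13, C18–C20), vinylmagnesium bromide (C1), (2R)-but-3-en-2-ol (C14), propanoic anhydride (C15–C17).

Assumption: C1–C20 are cembrane locants of the target (C1 ring-fusion CH, C3 lactone O–CH, C4 carbinol, C8 hydroperoxide carbon, C11/C12 oxirane, C15 CHMe, C16 C=O). Minor isomers (C15 epimer, Z-alkene from step 4) are removed by chromatography. The route is a design and has not been run.

## Route

Step 1
Reactants: 1 (2E,6E)-farnesol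
Product: 2 [(2S,3S)-3-[(3E)-4,8-dimethylnona-3,7-dien-1-yl]-3-methyloxiran-2-yl]methanol
Conditions: Ti(OiPr)4 (10 mol%), L-(+)-diethyl tartrate (12 mol%), t-BuOOH, 4 Å MS, CH2Cl2, −20 °C
Reagents that add atoms: tert-butyl hydroperoxide, CC(C)(C)OO
Why: Katsuki–Sharpless asymmetric epoxidation touches only the allylic-alcohol alkene, and L-(+)-tartrate delivers oxygen to the face that gives the (2S,3S)-oxirane (future C3/C4).

Step 2
Reactants: 2 [(2S,3S)-3-[(3E)-4,8-dimethylnona-3,7-dien-1-yl]-3-methyloxiran-2-yl]methanol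
Product: 4 (2S,3S)-2-[(3E)-4,8-dimethylnona-3,7-dien-1-yl]-2-methyl-3-(prop-2-en-1-yl)oxirane, via epoxy triflate 3 (not isolated)
Conditions: Tf2O, 2,6-lutidine, CH2Cl2, −78 °C; then CH2=CHMgBr (3 equiv), CuBr·SMe2 (20 mol%), THF, −78 → −40 °C
Reagents that add atoms: vinylmagnesium bromide, C=C[Mg]Br
Why: Triflation followed by copper-catalysed Grignard cross-coupling (SN2 displacement of the primary triflate, faster than oxirane opening at low temperature) forms the C1–C2 bond without touching either stereocentre.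

Step 3
Reactants: 5 (2R)-but-3-en-2-ol
Product: 6 (2R)-but-3-en-2-yl propanoate
Conditions: (EtCO)2O, DMAP (5 mol%), pyridine, 0 → 23 °C
Reagents that add atoms: propanoic anhydride, CCC(=O)OC(=O)CC
Why: DMAP-catalysed acyl transfer (nucleophilic-catalysis esterification) acylates the carbinol oxygen and breaks no bond at the stereocentre.

Step 4
Reactants: 4 (2S,3S)-2-[(3E)-4,8-dimethylnona-3,7-dien-1-yl]-2-methyl-3-(prop-2-en-1-yl)oxirane; 6 (2R)-but-3-en-2-yl propanoate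
Product: 7 (2R,3E)-5-[(2S,3S)-3-[(3E)-4,8-dimethylnona-3,7-dien-1-yl]-3-methyloxiran-2-yl]pent-3-en-2-yl propanoate
Conditions: second-generation Grubbs catalyst RuCl2(=CHPh)(H2IMes)(PCy3) (5 mol%), 6 (3 equiv), CH2Cl2, 40 °C
Reagents that add atoms: none
Why: Olefin cross-metathesis joins the monosubstituted alkene of 4 to allylic ester 6 with loss of ethene, gives the E-alkene under thermodynamic control, and leaves the sluggish trisubstituted alkenes and all stereocentres alone.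

Step 5
Reactants: 7 (2R,3E)-5-[(2S,3S)-3-[(3E)-4,8-dimethylnona-3,7-dien-1-yl]-3-methyloxiran-2-yl]pent-3-en-2-yl propanoate
Product: 11 (3S,4S,6R)-6-[(2S,5E)-2-hydroxy-6,10-dimethylundeca-5,9-dien-2-yl]-3-methyl-4-[(1E)-prop-1-en-1-yl]oxan-2-one, via silyl ketene acetal 8 (not isolated), via trimethylsilyl ester 9 (not isolated), via epoxy acid 10 (not isolated)
Conditions: LiN(iPr)2 (1.2 equiv), THF, −78 °C; Me3SiCl, −78 → 50 °C; aq. citric acid; then PPTS (10 mol%), CH2Cl2, 23 °C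
Reagents that add atoms: none
Why: Ireland–Claisen rearrangement of the (E)-silyl ketene acetal through a chair transition state transfers the (R)-carbinol chirality to C1 and sets C15 (E-ketene acetal plus E-alkene gives the 3,4-trans lactone relationship), and the freed 5,6-epoxy acid then closes by 6-exo-tet attack of the carboxyl group on C3 with inversion, which fixes C3 as R and leaves C4 (S) as the tertiary alcohol.

Step 6
Reactants: 11 (3S,4S,6R)-6-[(2S,5E)-2-hydroxy-6,10-dimethylundeca-5,9-dien-2-yl]-3-methyl-4-[(1E)-prop-1-en-1-yl]oxan-2-one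
Product: 12 (3S,4S,6R)-6-[(2S,5E,9E)-2,11-dihydroxy-6,10-dimethylundeca-5,9-dien-2-yl]-3-methyl-4-[(1E)-prop-1-en-1-yl]oxan-2-one
Conditions: SeO2 (20 mol%), t-BuOOH (3 equiv), salicylic acid (10 mol%), CH2Cl2, 23 °C
Reagents that add atoms: tert-butyl hydroperoxide, CC(C)(C)OO; selenium dioxide, O=[Se]=O (catalytic oxygen relay)
Why: Sharpless–Umbreit allylic oxidation (ene reaction then [2,3]-sigmatropic shift) oxidizes the E-methyl of the terminal isopropylidene group in preference to the internal trisubstituted and the disubstituted alkene and creates no stereocentre.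

Step 7
Reactants: 12 (3S,4S,6R)-6-[(2S,5E,9E)-2,11-dihydroxy-6,10-dimethylundeca-5,9-dien-2-yl]-3-methyl-4-[(1E)-prop-1-en-1-yl]oxan-2-one
Product: 13 (3S,4S,6R)-6-[(2S,5E)-2-hydroxy-8-[(2S,3S)-3-(hydroxymethyl)-3-methyloxiran-2-yl]-6-methyloct-5-en-2-yl]-3-methyl-4-[(1E)-prop-1-en-1-yl]oxan-2-one
Conditions: Ti(OiPr)4 (20 mol%), L-(+)-diethyl tartrate (24 mol%), t-BuOOH, 4 Å MS, CH2Cl2, −20 °C
Reagents that add atoms: tert-butyl hydroperoxide, CC(C)(C)OO
Why: A second Katsuki–Sharpless asymmetric epoxidation, reagent-controlled by L-(+)-tartrate, converts the (E)-2-methylallylic alcohol into the (11S,12S)-oxirane and ignores the non-allylic alkenes.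

Step 8
Reactants: 13 (3S,4S,6R)-6-[(2S,5E)-2-hydroxy-8-[(2S,3S)-3-(hydroxymethyl)-3-methyloxiran-2-yl]-6-methyloct-5-en-2-yl]-3-methyl-4-[(1E)-prop-1-en-1-yl]oxan-2-one
Product: 14 (3S,4S,6R)-6-[(2S,5E)-8-[(2S,3R)-3-formyl-3-methyloxiran-2-yl]-2-hydroxy-6-methyloct-5-en-2-yl]-3-methyl-4-[(1E)-prop-1-en-1-yl]oxan-2-one
Conditions: Dess–Martin periodinane, NaHCO3, CH2Cl2, 0 → 23 °C
Reagents that add atoms: none
Why: Dess–Martin oxidation converts the primary alcohol into the aldehyde under buffered conditions, the tertiary alcohol cannot be oxidized, and the quaternary α-carbon cannot epimerize (its descriptor changes to R only through the priority rules).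

Step 9
Reactants: 14 (3S,4S,6R)-6-[(2S,5E)-8-[(2S,3R)-3-formyl-3-methyloxiran-2-yl]-2-hydroxy-6-methyloct-5-en-2-yl]-3-methyl-4-[(1E)-prop-1-en-1-yl]oxan-2-one
Product: 15 (3S,4S,6R)-6-[(2S,5E)-8-[(2S,3S)-3-ethenyl-3-methyloxiran-2-yl]-2-hydroxy-6-methyloct-5-en-2-yl]-3-methyl-4-[(1E)-prop-1-en-1-yl]oxan-2-one
Conditions: Ph3PCH3Br, KN(SiMe3)2 (2.2 equiv of ylide), THF, −78 → 0 °C
Reagents that add atoms: methyltriphenylphosphonium bromide, C[P+](c1ccccc1)(c1ccccc1)c1ccccc1.[Br-]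
Why: Wittig methylenation of the aldehyde is fast at low temperature, leaves the lactone carbonyl alone, and gives the vinyl oxirane without creating or disturbing a stereocentre.

Step 10
Reactants: 15 (3S,4S,6R)-6-[(2S,5E)-8-[(2S,3S)-3-ethenyl-3-methyloxiran-2-yl]-2-hydroxy-6-methyloct-5-en-2-yl]-3-methyl-4-[(1E)-prop-1-en-1-yl]oxan-2-one
Product: 16 (1S,3R,4S,7E,11S,12S,15S)-11,12-epoxy-4-hydroxycembra-7,13-dien-16,3-olide as an E/Z mixture at C13=C14
Conditions: second-generation Hoveyda–Grubbs catalyst RuCl2(=CH-C6H4-2-OiPr)(H2IMes) (15 mol%), toluene (1 mM), 80 °C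
Reagents that add atoms: none
Why: Ring-closing metathesis between the vinyl oxirane and the propenyl group forms the C13=C14 bond of the 14-membered ring with loss of propene, and the new alkene geometry does not matter because the alkene is reduced in the next step.

Step 11
Reactants: 16 (1S,3R,4S,7E,11S,12S,15S)-11,12-epoxy-4-hydroxycembra-7,13-dien-16,3-olide
Product: 17 (1R,3R,4S,7E,11S,12S,15S)-11,12-epoxy-4-hydroxycembr-7-en-16,3-olide
Conditions: 2-nitrobenzenesulfonohydrazide, Et3N, CH2Cl2, 23 °C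
Reagents that add atoms: none
Why: Diimide reduction (concerted syn transfer of H2) saturates the 1,2-disubstituted C13=C14 alkene much faster than the trisubstituted C7=C8 alkene and, unlike metal-catalysed hydrogenation, does not open the allylic oxirane.

Step 12
Reactants: 17 (1R,3R,4S,7E,11S,12S,15S)-11,12-epoxy-4-hydroxycembr-7-en-16,3-olide
Product: 18 (1R,3R,4S,6E,8R,11S,12S,15S)-11,12-epoxy-8-hydroperoxy-4-hydroxycembr-6-en-16,3-olide
Conditions: O2, 5,10,15,20-tetraphenylporphyrin (1 mol%), CH2Cl2, 0 °C, visible light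
Reagents that add atoms: dioxygen, O=O
Why: The Schenck ene reaction of singlet oxygen with the only alkene bonds oxygen to C8 while an allylic hydrogen leaves C6 (cis effect) to give the E-6,7-alkene, and attack on the exposed outer face of the ring alkene is expected, not proven, to give 8R (substrate control).

## Compound list

1 | (2E,6E)-farnesol | CC(C)=CCC/C(C)=C/CC/C(C)=C/CO | starting material
2 | [(2S,3S)-3-[(3E)-4,8-dimethylnona-3,7-dien-1-yl]-3-methyloxiran-2-yl]methanol | CC(C)=CCC/C(C)=C/CC[C@]1(C)O[C@H]1CO | intermediate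
3 | [(2S,3S)-3-[(3E)-4,8-dimethylnona-3,7-dien-1-yl]-3-methyloxiran-2-yl]methyl trifluoromethanesulfonate | CC(C)=CCC/C(C)=C/CC[C@]1(C)O[C@H]1COS(=O)(=O)C(F)(F)F | intermediate (not isolated)
4 | (2S,3S)-2-[(3E)-4,8-dimethylnona-3,7-dien-1-yl]-2-methyl-3-(prop-2-en-1-yl)oxirane | CC(C)=CCC/C(C)=C/CC[C@]1(C)O[C@H]1CC=C | intermediate
5 | (2R)-but-3-en-2-ol | C=C[C@@H](C)O | starting material
6 | (2R)-but-3-en-2-yl propanoate | C=C[C@@H](C)OC(=O)CC | intermediate
7 | (2R,3E)-5-[(2S,3S)-3-[(3E)-4,8-dimethylnona-3,7-dien-1-yl]-3-methyloxiran-2-yl]pent-3-en-2-yl propanoate | CC(C)=CCC/C(C)=C/CC[C@]1(C)O[C@H]1C/C=C/[C@@H](C)OC(=O)CC | intermediate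
8 | (E)-trimethylsilyl ketene acetal of 7 (methyl cis to the allylic oxygen) | CC(C)=CCC/C(C)=C/CC[C@]1(C)O[C@H]1C/C=C/[C@@H](C)O/C(O[Si](C)(C)C)=C\C | intermediate (not isolated)
9 | trimethylsilyl (2S,3S,4E)-3-{[(2S,3S)-3-[(3E)-4,8-dimethylnona-3,7-dien-1-yl]-3-methyloxiran-2-yl]methyl}-2-methylhex-4-enoate | CC(C)=CCC/C(C)=C/CC[C@]1(C)O[C@H]1C[C@@H](/C=C/C)[C@H](C)C(=O)O[Si](C)(C)C | intermediate (not isolated)
10 | (2S,3S,4E)-3-{[(2S,3S)-3-[(3E)-4,8-dimethylnona-3,7-dien-1-yl]-3-methyloxiran-2-yl]methyl}-2-methylhex-4-enoic acid | CC(C)=CCC/C(C)=C/CC[C@]1(C)O[C@H]1C[C@@H](/C=C/C)[C@H](C)C(=O)O | intermediate (not isolated)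
11 | (3S,4S,6R)-6-[(2S,5E)-2-hydroxy-6,10-dimethylundeca-5,9-dien-2-yl]-3-methyl-4-[(1E)-prop-1-en-1-yl]oxan-2-one | C[C@@H]1C(=O)O[C@H](C[C@H]1/C=C/C)[C@@](C)(O)CC/C=C(C)/CCC=C(C)C | intermediate
12 | (3S,4S,6R)-6-[(2S,5E,9E)-2,11-dihydroxy-6,10-dimethylundeca-5,9-dien-2-yl]-3-methyl-4-[(1E)-prop-1-en-1-yl]oxan-2-one | C[C@@H]1C(=O)O[C@H](C[C@H]1/C=C/C)[C@@](C)(O)CC/C=C(C)/CC/C=C(C)/CO | intermediate
13 | (3S,4S,6R)-6-[(2S,5E)-2-hydroxy-8-[(2S,3S)-3-(hydroxymethyl)-3-methyloxiran-2-yl]-6-methyloct-5-en-2-yl]-3-methyl-4-[(1E)-prop-1-en-1-yl]oxan-2-one | C[C@@H]1C(=O)O[C@H](C[C@H]1/C=C/C)[C@@](C)(O)CC/C=C(C)/CC[C@@H]1O[C@@]1(C)CO | intermediate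
14 | (3S,4S,6R)-6-[(2S,5E)-8-[(2S,3R)-3-formyl-3-methyloxiran-2-yl]-2-hydroxy-6-methyloct-5-en-2-yl]-3-methyl-4-[(1E)-prop-1-en-1-yl]oxan-2-one | C[C@@H]1C(=O)O[C@H](C[C@H]1/C=C/C)[C@@](C)(O)CC/C=C(C)/CC[C@@H]1O[C@@]1(C)C=O | intermediate
15 | (3S,4S,6R)-6-[(2S,5E)-8-[(2S,3S)-3-ethenyl-3-methyloxiran-2-yl]-2-hydroxy-6-methyloct-5-en-2-yl]-3-methyl-4-[(1E)-prop-1-en-1-yl]oxan-2-one | C[C@@H]1C(=O)O[C@H](C[C@H]1/C=C/C)[C@@](C)(O)CC/C=C(C)/CC[C@@H]1O[C@@]1(C)C=C | intermediate
16 | (1S,3R,4S,7E,11S,12S,15S)-11,12-epoxy-4-hydroxycembra-7,13-dien-16,3-olide (E/Z mixture at C13=C14) | C[C@@H]1C(=O)O[C@@H]2C[C@H]1C=C[C@]1(C)O[C@H]1CC/C(C)=C/CC[C@]2(C)O | intermediate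
17 | (1R,3R,4S,7E,11S,12S,15S)-11,12-epoxy-4-hydroxycembr-7-en-16,3-olide | C[C@@H]1C(=O)O[C@@H]2C[C@H]1CC[C@]1(C)O[C@H]1CC/C(C)=C/CC[C@]2(C)O | intermediate
18 | (1R,3R,4S,6E,8R,11S,12S,15S)-11,12-epoxy-8-hydroperoxy-4-hydroxycembr-6-en-16,3-olide (CNP0297487.3) | C[C@@H]1C(=O)O[C@@H]2C[C@H]1CC[C@]1(C)O[C@H]1CC[C@@](C)(OO)/C=C/C[C@]2(C)O | target

## Step count and risks

Total step count: 12. Longest linear sequence: 11 steps (1 → 18 through steps 1, 2 and 4–12).

Steps most likely to fail: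

Step 12, the ene reaction. Abstraction of a C19 hydrogen gives the exocyclic-methylene secondary hydroperoxide as a competitor, and the face of attack at C8 rests on ring conformation only. The fallback sets out from 17 and comes back at 18, and it replaces the concerted ene reaction by an ionic anti-addition followed by elimination. The tertiary alcohol of 17 is capped (Me3SiOTf, 2,6-lutidine) as the trimethylsilyl ether F6, so that it cannot trap the bromonium ion. Bromohydroperoxidation (1,3-dibromo-5,5-dimethylhydantoin, anhydrous H2O2 in Et2O, −40 °C) puts OOH on the tertiary carbon C8 and Br on C7 in an anti sense, giving the bromo hydroperoxide F7. Here oxygen enters on the face opposite to the one the electrophile attacks, so the C8 outcome is complementary to direct photooxygenation and the regiochemistry is fixed. The hydroperoxide is masked with 2-methoxypropene/PPTS as the peroxyketal F8. E2 elimination of HBr toward C6 (DBU, toluene, 80 °C; C8 has no hydrogen) gives the allylic peroxyketal F9. AcOH/THF/H2O removes both masks and returns 18.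

Step 10, the ring-closing metathesis. The vinyl group sits on a quaternary oxirane carbon, the partner is an internal alkene on a tertiary carbon, and a bridged 14-membered ring must form. The fallback sets out from 14 and comes back at 16, and it uses relay ring-closing metathesis. Aldehyde 14 is treated with the ylide from hex-5-en-1-yltriphenylphosphonium bromide and KN(SiMe3)2 to give the relay triene F5. The ruthenium catalyst then loads at the unhindered terminal alkene, expels cyclopentene, and is delivered directly onto C13 for closure onto the propenyl group.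

Step 2, displacement of an epoxy triflate by a vinyl Grignard reagent. Oxirane opening or elimination may win. The fallback sets out from 2 (through triflate 3) and comes back at 7, and it replaces both the sp3–sp2 coupling and the cross-metathesis by an acetylide alkylation. Commercial (2R)-but-3-yn-2-ol is silylated (t-BuMe2SiCl, imidazole) to tert-butyl{[(2R)-but-3-yn-2-yl]oxy}dimethylsilane F1. Its lithium acetylide (n-BuLi, THF/DMPU, −78 °C) displaces the triflate of 3 to give the epoxy alkyne F2. Bu4NF gives the propargylic alcohol F3. Hydroxyl-directed trans-hydroalumination with NaAlH2(OCH2CH2OMe)2 (Et2O, −20 → 0 °C) gives the pure (E)-allylic alcohol F4, and propanoic anhydride/DMAP then gives 7.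

## Further compounds

F1 | step 2 | tert-butyl{[(2R)-but-3-yn-2-yl]oxy}dimethylsilane | C#C[C@@H](C)O[Si](C)(C)C(C)(C)C
F2 | step 2 | tert-butyl{[(2R)-5-[(2S,3S)-3-[(3E)-4,8-dimethylnona-3,7-dien-1-yl]-3-methyloxiran-2-yl]pent-3-yn-2-yl]oxy}dimethylsilane | CC(C)=CCC/C(C)=C/CC[C@]1(C)O[C@H]1CC#C[C@@H](C)O[Si](C)(C)C(C)(C)C
F3 | step 2 | (2R)-5-[(2S,3S)-3-[(3E)-4,8-dimethylnona-3,7-dien-1-yl]-3-methyloxiran-2-yl]pent-3-yn-2-ol | CC(C)=CCC/C(C)=C/CC[C@]1(C)O[C@H]1CC#C[C@@H](C)O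
F4 | step 2 | (2R,3E)-5-[(2S,3S)-3-[(3E)-4,8-dimethylnona-3,7-dien-1-yl]-3-methyloxiran-2-yl]pent-3-en-2-ol | CC(C)=CCC/C(C)=C/CC[C@]1(C)O[C@H]1C/C=C/[C@@H](C)O
F5 | step 10 | (3S,4S,6R)-6-[(2S,5E)-8-[(2S,3S)-3-[(1Z)-hepta-1,6-dien-1-yl]-3-methyloxiran-2-yl]-2-hydroxy-6-methyloct-5-en-2-yl]-3-methyl-4-[(1E)-prop-1-en-1-yl]oxan-2-one | C[C@@H]1C(=O)O[C@H](C[C@H]1/C=C/C)[C@@](C)(O)CC/C=C(C)/CC[C@@H]1O[C@@]1(C)/C=C\CCCC=C
F6 | step 12 | (1R,3R,4S,7E,11S,12S,15S)-11,12-epoxy-4-(trimethylsilyloxy)cembr-7-en-16,3-olide | C[C@@H]1C(=O)O[C@@H]2C[C@H]1CC[C@]1(C)O[C@H]1CC/C(C)=C/CC[C@]2(C)O[Si](C)(C)C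
F7 | step 12 | (1R,3R,4S,7S,8R,11S,12S,15S)-7-bromo-11,12-epoxy-8-hydroperoxy-4-(trimethylsilyloxy)cembran-16,3-olide | C[C@@H]1C(=O)O[C@@H]2C[C@H]1CC[C@]1(C)O[C@H]1CC[C@@](C)(OO)[C@@H](Br)CC[C@]2(C)O[Si](C)(C)C
F8 | step 12 | (1R,3R,4S,7S,8R,11S,12S,15S)-7-bromo-11,12-epoxy-8-[(2-methoxypropan-2-yl)peroxy]-4-(trimethylsilyloxy)cembran-16,3-olide | C[C@@H]1C(=O)O[C@@H]2C[C@H]1CC[C@]1(C)O[C@H]1CC[C@@](C)(OOC(C)(C)OC)[C@@H](Br)CC[C@]2(C)O[Si](C)(C)C
F9 | step 12 | (1R,3R,4S,6E,8R,11S,12S,15S)-11,12-epoxy-8-[(2-methoxypropan-2-yl)peroxy]-4-(trimethylsilyloxy)cembr-6-en-16,3-olide | C[C@@H]1C(=O)O[C@@H]2C[C@H]1CC[C@]1(C)O[C@H]1CC[C@@](C)(OOC(C)(C)OC)/C=C/C[C@]2(C)O[Si](C)(C)C
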